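## Structural features

The target, (5S,6S,7R,8S)-6,7,8-trihydroxy-5-{[7-hydroxy-4-oxo-2-(2-phenylethyl)-4H-chromen-6-yl]oxy}-2-(2-phenylethyl)-5,6,7,8-tetrahydro-4H-chromen-4-one, is built from two 2-(2-phenylethyl)chromone units. One unit is a fully aromatic 6,7-dioxygenated chromone. In the other, a saturated tetra-oxygenated carbocycle (ring A, C4a–C5–C6–C7–C8–C8a) is fused to a 4-pyranone (ring B) through the C4a=C8a double bond. The units are joined by a secondary alkyl aryl ether from C5 of ring A to the C6 oxygen of the aromatic chromone, whose C7 hydroxyl is free and ortho to the ether. C5 to C8 are four contiguous stereocentres with 5,6-trans, 6,7-cis, 7,8-trans and 5,8-cis relationships. The C5–OAr and C8–OH bonds are allylic to C4a=C8a, so acid can ionise them and hydrogenolysis can cleave them; whenever C4a becomes sp3 next to the C4 carbonyl, the C5 aryloxy group is β to an enolisable centre and can be eliminated. Both chromone rings are attacked by hydride, organometallics and hydroxide. The real difficulty is to make the hindered C5 aryl ether with defined configuration and keep it while ring B is closed. The key step uses the fact that C8a is the β-carbon of the enone C4(=O)–C4a=C8a and that O1 can come from the enol of a C2 carbonyl in the side chain, so ring B closes by O1–C8a bond formation with C4a sp2 in every isolated compound.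

## Logic of the disconnections

**22 ⇒ 21.** The O–Si bond at C8, the two acetal C–O bonds at C6 and C7, and the O–CH2 bond of the aryl methoxymethyl acetal are cut. All three groups fall in acid, so one step suffices. An acetal is chosen for the phenol instead of a benzyl ether because hydrogenolysis would have to spare two allylic C–O bonds and two pyranone double bonds. The demand is an acid treatment mild enough not to ionise C5–OAr.

**21 ⇒ 19 (through 20).** The O1–C8a bond is cut and ring B opens to an enone carrying a β-diketone. Ring B and its aromaticity then arise in one catalytic oxidation from an open chain. The demand is that dehydrogenation across C4a–C8a outruns loss of the C5 aryloxide and that the allylic ethers at C5 and C8 are spared.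

**19 ⇒ 18 ⇒ 16 + 17.** The C2–C3 bond is cut (aldol), followed by an oxidation-level adjustment. The ring-A methyl ketone is the nucleophile and a cheap aldehyde the electrophile. No hydride or organometallic reagent is used once the aromatic chromone is attached; reducing an ester to an aldehyde at that stage would not spare the chromone. The demand is kinetic enolisation at the methyl group in the presence of the chromone 2-methylene.

**16 ⇒ 9 + 15.** The C5–O bond is cut on the alkyl side. A phenol is a good nucleophile for a π-allyl electrophile, and substitution with net retention carries over the C5 configuration set earlier. This avoids coupling a hindered secondary alcohol with an electron-rich aryl halide. The route becomes convergent with two halves of similar size. The demand is attack at the C5 terminus and not at C8a, on the face opposite the metal.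

**9 ⇒ 8 ⇒ 7 ⇒ 6.** The C4a–O bond (dehydration), the acetyl group, and the C4a–O and C5–O bonds (dihydroxylation) are cut. Together these steps oxygenate C5 and move the double bond from C4a=C5 to C4a=C8a. The dihydroxylation sets C5, the only stereocentre not present in 1. The demands are addition anti to the acetonide and elimination toward C8a only.

**6 ⇒ 4 (through 5) ⇒ 3 ⇒ 1 (through 2).** The bond from C4 to the methyl carbon (C3), the silyl ether, the acetonide and the methyl ester are cut. Compound 1 already holds ring A, C4 and the C6, C7 and C8 oxygens in the right absolute configuration. Making the methyl ketone here fixes the acyl oxidation level before any sensitive group is present.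

**15 ⇒ 14 ⇒ 13 ⇒ 10 + 11 (through 12).** The methoxymethyl O–C bond, the two O–CH3 bonds, then O1'–C2' and C2'–C3' of the aromatic chromone are cut. Compound 10 already carries the oxygen that becomes O–C6'. The demand is selective protection of the more acidic 7'-hydroxyl.

## Other disconnections considered

**Alternative 1:** The cut removes the C5–O and C8–O bonds together and leads to diene A1, the acetonide of methyl (1S,2R)-1,2-dihydroxycyclohexa-3,5-diene-1-carboxylate. Forward, singlet oxygen would add across the diene termini of A1 in a [4+2] cycloaddition on the face away from the acetonide to give endoperoxide A2. In A2 the peroxide carbons are the future C5 and C8, the acetonide carbons the future C4a and C8a, and the ester carbon the future C4.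
- In its favour: two C–O bonds and the cis C5/C8 relationship of 22 would arise in one pericyclic step under control of a rigid acetonide.
- Against it: A2 has an oxygen on C4a that 22 lacks and none on C6 and C7. The C6=C7 alkene would have to be dihydroxylated from the face shielded by the acetonide-bearing bridge, so the peroxide would have to be reduced first. The two resulting allylic hydroxyls would then need to be told apart before O-arylation next to a fully substituted carbon. Removing the C4a oxygen would pass through a C8a ketone with an sp3, doubly activated C4a, which is the β-aryloxy carbonyl arrangement that eliminates.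
- Comparison: on structure, A2 is the better source of the C5 and C8 oxygens (the chosen plan needs steps 4–6 for the C5 oxygen alone), while 1 is the better source of the C6 and C7 oxygens and of an sp2 C4a. On mechanism, the cycloaddition is at least the equal of step 13 in predictability and better in facial control; the steps after it are not. On step economy, ring oxygenation would be shorter but the whole route probably longer.

**Alternative 2:** The cut is the C8–C8a bond and leads to the open-chain dialdehyde A3, a 2-deoxyhexodialdose with a 4-methoxybenzyl ether on the future C5 oxygen and an acetonide on the future C6 and C7 oxygens. Forward, a triazolium-derived N-heterocyclic carbene with a weak amine base would turn the C8a aldehyde into an acyl anion equivalent that adds to the C8 aldehyde (intramolecular benzoin reaction), closing ring A as acyloin A4.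
- In its favour: a metal-free, catalytic ring closure under mild conditions, with C8a at the ketone level needed for O1 and all four ring oxygens present.
- Against it: the two aldehydes must be told apart. C8 is a new stereocentre next to an epimerisable acyloin that can tautomerise through the enediol. In A4, C4a is a methylene α to the ketone with the C5 oxygen in the β-position, so the basic carbene conditions and every later enolisation (C-acylation at C4a to bring in C4, pyranone formation) invite β-elimination. The aryl ether would still have to be made after removing the 4-methoxybenzyl group.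
- Comparison: on structure, A4 equals the chosen plan in oxygenation but lacks C4 and the aryl ether. On mechanism, the carbene step is better than step 13 in one respect, since no zerovalent palladium is present to threaten an allylic ether, but it is worse in creating a stereocentre under weak control. On step economy, it would be clearly longer.

**Alternative 3:** The cut is the C4a–C5 bond and leads to A5, an aryl 2,3,4-tri-O-benzyl-6-deoxy-α-D-lyxo-hex-5-enopyranoside (D-manno configuration at C2–C4, aryl = 7-benzyloxy-4-oxo-2-(2-phenylethyl)chromen-6-yl). Forward, TiCl3(Oi-Pr) (tetravalent titanium) would open A5 at the ring oxygen. The titanium enolate carbon (future C4a) would then attack the aryloxy-stabilised oxocarbenium carbon (future C5) in a Ferrier-type carbocyclisation that keeps the aglycone, giving cyclohexanone A6.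
- In its favour: the aryl ether would be made as an ordinary 1,2-trans aryl glycoside, which is more reliable than any etherification of a hindered carbinol. The C6, C7 and C8 stereocentres come from the sugar, and C8a arrives as a ketone.
- Against it: A6 is a β-aryloxy ketone with an sp3 C4a, so the Lewis acid itself and the later C4a acylation threaten the ether by elimination. C5 passes through a planar oxocarbenium ion, so retention is not assured. The chromone carbonyl competes for titanium, and three benzyl ethers would need a final hydrogenolysis beside allylic C–O bonds.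
- Comparison: on structure, A5/A6 are better than the chosen plan in how the aryl ether is secured. On mechanism, the chosen plan is safer because C4a stays sp2. On step economy, the two are about equal up to the carbocycle, and the alternative is longer after it.

Key step: step 13

## Remarks before the steps

- **Locants and faces.** Ring A carbons carry the target locants C4a, C5, C6, C7, C8, C8a; in shikimate numbering these are C1, C2, C3, C4, C5, C6. "Upper face" is the face of the C8 oxygen; the acetonide lies on the lower face. Ar = 7-(methoxymethoxy)-4-oxo-2-(2-phenylethyl)-4H-chromen-6-yl.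
- **Configuration check.** Compound 1 is (3R,4S,5R); with the mapping above its three stereocentres coincide with C6, C7 and C8 of 22. The configurations of 19, 21, A2, A4 and A6 agree with 22, so no structure needed correction.
- **Design choices.** The phenol carries a methoxymethyl group, so one acid step ends the synthesis. The acyl group is brought to the ketone level before the chromone is attached. The C5 ether is made by allylic substitution with the phenol as nucleophile.
- **Assumption.** Compounds 10 and 17 are taken as purchasable; 10 already holds the oxygen that becomes O–C6 of the aromatic chromone.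

## Route

Step 1
Reactants: 1 (−)-shikimic acid
Product: 3 methyl 3,4-O-isopropylidene shikimate, via methyl shikimate 2 (not isolated)
Conditions: MeOH, CSA (cat.), reflux; evaporate; Me2C(OMe)2, acetone, CSA (cat.), rt
Reagents that add atoms: methanol, CO; 2,2-dimethoxypropane, COC(C)(C)OC
Why: Fischer esterification followed by acetalisation; only the cis-3,4-diol can form the five-membered acetonide, so the trans 5-OH stays free and no stereocentre is touched.

Step 2
Reactants: 3 methyl 3,4-O-isopropylidene shikimate
Product: 4 methyl 5-O-(tert-butyldimethylsilyl)-3,4-O-isopropylidene shikimate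
Conditions: TBSCl, imidazole, DMF, rt
Reagents that add atoms: tert-butyldimethylsilyl chloride, CC(C)(C)[Si](C)(C)Cl
Why: Standard silylation of the only free hydroxyl; the bulky silyl ether later shields the upper face at C8a in step 10.

Step 3
Reactants: 4 methyl 5-O-(tert-butyldimethylsilyl)-3,4-O-isopropylidene shikimate
Product: 6 1-[5-(tert-butyldimethylsilyloxy)-3,4-(isopropylidenedioxy)cyclohex-1-en-1-yl]ethanone, via Weinreb amide 5 (not isolated)
Conditions: MeNH(OMe)·HCl, i-PrMgCl, THF, −20 °C; then MeMgBr, −20 → 0 °C; aq. NH4Cl
Reagents that add atoms: methylmagnesium bromide, C[Mg]Br; N,O-dimethylhydroxylamine hydrochloride, CNOC.Cl (its atoms are in 5 only, not in 6)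
Why: Transamidation of the ester with ClMgN(OMe)Me made in the flask gives Weinreb amide 5, whose chelated MeMgBr adduct releases the ketone only on work-up, so over-addition and 1,4-addition are avoided; if the one-flask procedure proved untidy, 5 could be isolated.

Step 4
Reactants: 6 1-[5-(tert-butyldimethylsilyloxy)-3,4-(isopropylidenedioxy)cyclohex-1-en-1-yl]ethanone
Product: 7 1-[1,2-dihydroxy-3,4-(isopropylidenedioxy)-5-(tert-butyldimethylsilyloxy)cyclohexyl]ethanone (1-OH and 2-OH on the upper face)
Conditions: K2OsO2(OH)4 (2 mol %), NMO, citric acid, t-BuOH/H2O, rt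
Reagents that add atoms: osmium tetroxide (formed from K2OsO2(OH)4), O=[Os](=O)(=O)=O; its oxygen is replenished from N-methylmorpholine N-oxide, C[N+]1([O-])CCOCC1, and water, O
Why: Upjohn dihydroxylation; osmium tetroxide adds suprafacially to the face of the alkene opposite the allylic acetonide oxygen (Kishi's rule), so the secondary hydroxyl at the future C5 is trans to the C6 oxygen and the tertiary hydroxyl lies on the same upper face; citric acid keeps turnover with the electron-poor enone.

Step 5
Reactants: 7 the diol from step 4
Product: 8 2-O-acetate of 7 (future C5 acetate, tertiary hydroxyl free)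
Conditions: Ac2O, pyridine, DMAP (cat.), CH2Cl2, 0 °C
Reagents that add atoms: acetic anhydride, CC(=O)OC(C)=O
Why: DMAP-catalysed acetylation of the secondary hydroxyl; the tertiary α-ketol hydroxyl is too hindered to react, and the C5 configuration is untouched.

Step 6
Reactants: 8 the monoacetate from step 5
Product: 9 1-[6-acetoxy-4,5-(isopropylidenedioxy)-3-(tert-butyldimethylsilyloxy)cyclohex-1-en-1-yl]ethanone (C5 acetate and C8 silyl ether on the upper face, C4a=C8a alkene)
Conditions: Burgess reagent, toluene, 70 °C
Reagents that add atoms: none
Why: Burgess dehydration by syn-elimination (Ei) of the tertiary sulfamate; the only hydrogen syn to the upper-face C4a–O bond is on C8a (the C5 hydrogen is trans to it), so the alkene forms as C4a=C8a and the allylic acetate is kept; an E1 path through an α-acyl cation is disfavoured.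

Step 7
Reactants: 10 2'-hydroxy-4',5'-dimethoxyacetophenone; 11 3-phenylpropanoyl chloride
Product: 13 6,7-dimethoxy-2-(2-phenylethyl)-4H-chromen-4-one, via diketone 12 (not isolated)
Conditions: LiN(SiMe3)2 (3.1 equiv), THF, −78 °C; 11, −78 → 0 °C; aq. HCl; then AcOH, H2SO4 (cat.), 95 °C
Reagents that add atoms: none
Why: C-acylation of the phenoxide–enolate dianion gives the 1,3-diketone directly (Baker–Venkataraman-type product), and acid cyclodehydration closes the 4-pyranone.

Step 8
Reactants: 13 6,7-dimethoxy-2-(2-phenylethyl)-4H-chromen-4-one
Product: 14 6,7-dihydroxy-2-(2-phenylethyl)-4H-chromen-4-one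
Conditions: BBr3, CH2Cl2, −78 °C → rt; MeOH, H2O
Reagents that add atoms: none
Why: Lewis-acid cleavage of both aryl methyl ethers; chromones tolerate BBr3 as their carbonyl complexes.

Step 9
Reactants: 14 6,7-dihydroxy-2-(2-phenylethyl)-4H-chromen-4-one
Product: 15 6-hydroxy-7-(methoxymethoxy)-2-(2-phenylethyl)-4H-chromen-4-one
Conditions: MOMCl (1.05 equiv), i-Pr2NEt (1.1 equiv), DMF, 0 °C
Reagents that add atoms: chloromethyl methyl ether, COCCl
Why: O-Alkylation of the more acidic 7-hydroxyl, which is para to the ring carbon bearing the carbonyl and so is ionised first by one equivalent of base; the 6-hydroxyl stays free, as is known for 6,7-dihydroxycoumarins.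

Step 10
Reactants: 9 the allylic acetate from step 6; 15 6-hydroxy-7-(methoxymethoxy)-2-(2-phenylethyl)-4H-chromen-4-one
Product: 16 1-[6-(ArO)-4,5-(isopropylidenedioxy)-3-(tert-butyldimethylsilyloxy)cyclohex-1-en-1-yl]ethanone (C5 aryl ether on the upper face)
Conditions: Pd2(dba)3·CHCl3 (2.5 mol %), PPh3 (12 mol %), Cs2CO3, THF, rt
Reagents that add atoms: none
Why: Tsuji–Trost allylic etherification; zerovalent palladium ionises the C5 acetate with inversion to the 2-acyl (π-allyl)Pd(PPh3)2 cation with the metal on the lower face, and the cesium phenoxide of 15 attacks from the upper face, so C5 is retained overall (ArO trans to the C6 oxygen). The C5 terminus is preferred because upper-face approach to C8a is blocked by the neighbouring C8 silyl ether, whereas the C6 oxygen next to C5 points down.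

Step 11
Reactants: 16 the aryl ether methyl ketone from step 10; 17 3-phenylpropanal
Product: 18 3-hydroxy-1-[6-(ArO)-4,5-(isopropylidenedioxy)-3-(tert-butyldimethylsilyloxy)cyclohex-1-en-1-yl]-5-phenylpentan-1-one (both carbinol epimers)
Conditions: LiN(SiMe3)2 (1.05 equiv), THF, −78 °C; 17; AcOH, −78 °C
Reagents that add atoms: none
Why: Crossed aldol addition of the kinetic lithium enolate (the methyl group holds the only α-hydrogens of the enone) to the aldehyde; the enolate carbon is not conjugated with C4a, so the C5 aryloxy group is not β to a carbanion, and the chromone is a poor electrophile at −78 °C. The new carbinol centre is removed in step 12.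

Step 12
Reactants: 18 the aldol adduct from step 11
Product: 19 1-[6-(ArO)-4,5-(isopropylidenedioxy)-3-(tert-butyldimethylsilyloxy)cyclohex-1-en-1-yl]-5-phenylpentane-1,3-dione (key-step precursor)
Conditions: Dess–Martin periodinane, NaHCO3, CH2Cl2, 0 °C → rt
Reagents that add atoms: none
Why: Dess–Martin oxidation of the β-hydroxy ketone to the 1,3-diketone under buffered, non-basic conditions; 19 should be used at once because base would trigger cyclisation with loss of aryloxide.

Step 13
Reactants: 19 the enone β-diketone from step 12
Product: 21 6,7-O-isopropylidene-8-O-(tert-butyldimethylsilyl)-7'-O-(methoxymethyl) derivative of the target, via C4a-bound Pd(O2CCF3) enolate 20 (not isolated)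
Conditions: Pd(O2CCF3)2 (20 mol %), O2 (1 atm), DMSO, 4 Å MS, 50 °C
Reagents that add atoms: none
Why: The diketone reacts as its C2 enol: Pd(O2CCF3)2 (divalent palladium) binds the C4a=C8a alkene on the lower face, which is free of the C5 aryloxy and C8 silyloxy groups, and the enol oxygen adds to C8a from the upper face (anti-oxypalladation of the Wacker type) to give the cis-fused C4a-bound palladium enolate 20. syn β-Hydride elimination of the C8a hydrogen, which lies on the metal's face and is α to O1, re-forms C4a=C8a inside the new 4-pyranone, and O2 in DMSO returns zerovalent palladium to the divalent state. The closest known reaction type is the palladium-catalysed aerobic oxidative cyclisation of 2'-hydroxychalcones to flavones and of β-hydroxy enones to dihydropyranones. Ring B closes in the 6-endo-trig mode by O1–C8a bond formation; attack through C3 would need a four-membered ring. No stereocentre is created, because the sp3 centres C4a and C8a of 20 are erased again and C5–C8 are not touched. Hydride loss toward C8a and not C5 is secured by the gain of pyranone aromaticity and by the C8a–H bond being next to oxygen. The C5 aryloxy group should survive because in 20 it is anti to palladium, which bars syn β-aryloxide elimination, and because the medium is free of base, which suppresses E1cB loss from a free enolate. The allylic ethers at C5 and C8 should not be ionised, since phosphine-free zerovalent palladium is trapped by O2 faster than it inserts.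

Step 14
Reactants: 21 the protected target from step 13
Product: 22 (5S,6S,7R,8S)-6,7,8-trihydroxy-5-{[7-hydroxy-4-oxo-2-(2-phenylethyl)-4H-chromen-6-yl]oxy}-2-(2-phenylethyl)-5,6,7,8-tetrahydro-4H-chromen-4-one
Conditions: CF3CO2H/H2O (9:1), 0 °C → rt
Reagents that add atoms: none
Why: Acid hydrolysis removes the isopropylidene acetal, the aryl methoxymethyl acetal and the secondary silyl ether in one operation without breaking a C–O bond at a stereocentre; cold, short exposure is chosen because C5–OAr is the one bond that could ionise.

## Compound list

1 | (−)-shikimic acid, (3R,4S,5R)-3,4,5-trihydroxycyclohex-1-ene-1-carboxylic acid | OC(=O)C1=C[C@@H](O)[C@@H](O)[C@H](O)C1 | starting material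
2 | methyl shikimate | COC(=O)C1=C[C@@H](O)[C@@H](O)[C@H](O)C1 | intermediate (not isolated)
3 | methyl 3,4-O-isopropylidene shikimate, methyl (3R,4S,5R)-5-hydroxy-3,4-(isopropylidenedioxy)cyclohex-1-ene-1-carboxylate | COC(=O)C1=C[C@@H](OC(C)(C)O2)[C@@H]2[C@H](O)C1 | intermediate
4 | methyl 5-O-(tert-butyldimethylsilyl)-3,4-O-isopropylidene shikimate | COC(=O)C1=C[C@@H](OC(C)(C)O2)[C@@H]2[C@H](O[Si](C)(C)C(C)(C)C)C1 | intermediate
5 | N-methoxy-N-methyl amide of 5-O-(tert-butyldimethylsilyl)-3,4-O-isopropylidene shikimic acid (Weinreb amide) | CON(C)C(=O)C1=C[C@@H](OC(C)(C)O2)[C@@H]2[C@H](O[Si](C)(C)C(C)(C)C)C1 | intermediate (not isolated)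
6 | 1-[5-(tert-butyldimethylsilyloxy)-3,4-(isopropylidenedioxy)cyclohex-1-en-1-yl]ethanone, shikimate configuration (3,4-cis, 4,5-trans) | CC(=O)C1=C[C@@H](OC(C)(C)O2)[C@@H]2[C@H](O[Si](C)(C)C(C)(C)C)C1 | intermediate
7 | 1-[1,2-dihydroxy-3,4-(isopropylidenedioxy)-5-(tert-butyldimethylsilyloxy)cyclohexyl]ethanone; 1-OH, 2-OH and 5-OTBS on the upper face, acetonide on the lower face | CC(=O)[C@@]1(O)[C@H](O)[C@@H](OC(C)(C)O2)[C@@H]2[C@H](O[Si](C)(C)C(C)(C)C)C1 | intermediate
8 | 2-O-acetate of 7 (secondary acetate at the future C5, tertiary hydroxyl free) | CC(=O)[C@@]1(O)[C@H](OC(C)=O)[C@@H](OC(C)(C)O2)[C@@H]2[C@H](O[Si](C)(C)C(C)(C)C)C1 | intermediate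
9 | 1-[6-acetoxy-4,5-(isopropylidenedioxy)-3-(tert-butyldimethylsilyloxy)cyclohex-1-en-1-yl]ethanone; C5 acetate and C8 silyl ether on the upper face, 6,7-acetonide on the lower face | C1=C(C(C)=O)[C@H](OC(C)=O)[C@@H](OC(C)(C)O2)[C@@H]2[C@@H]1O[Si](C)(C)C(C)(C)C | intermediate
10 | 2'-hydroxy-4',5'-dimethoxyacetophenone | CC(=O)c1cc(OC)c(OC)cc1O | starting material
11 | 3-phenylpropanoyl chloride | O=C(Cl)CCc1ccccc1 | starting material
12 | 1-(2-hydroxy-4,5-dimethoxyphenyl)-5-phenylpentane-1,3-dione | COc1cc(O)c(cc1OC)C(=O)CC(=O)CCc1ccccc1 | intermediate (not isolated)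
13 | 6,7-dimethoxy-2-(2-phenylethyl)-4H-chromen-4-one | COc1cc2oc(CCc3ccccc3)cc(=O)c2cc1OC | intermediate
14 | 6,7-dihydroxy-2-(2-phenylethyl)-4H-chromen-4-one | Oc1cc2oc(CCc3ccccc3)cc(=O)c2cc1O | intermediate
15 | 6-hydroxy-7-(methoxymethoxy)-2-(2-phenylethyl)-4H-chromen-4-one | COCOc1cc2oc(CCc3ccccc3)cc(=O)c2cc1O | intermediate
16 | 1-[6-(ArO)-4,5-(isopropylidenedioxy)-3-(tert-butyldimethylsilyloxy)cyclohex-1-en-1-yl]ethanone; aryloxy and silyloxy on the upper face | C1=C(C(C)=O)[C@H](Oc3cc4c(=O)cc(CCc5ccccc5)oc4cc3OCOC)[C@@H](OC(C)(C)O2)[C@@H]2[C@@H]1O[Si](C)(C)C(C)(C)C | intermediate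
17 | 3-phenylpropanal | O=CCCc1ccccc1 | starting material
18 | 3-hydroxy-1-[6-(ArO)-4,5-(isopropylidenedioxy)-3-(tert-butyldimethylsilyloxy)cyclohex-1-en-1-yl]-5-phenylpentan-1-one, both carbinol epimers | C1=C(C(=O)CC(O)CCc6ccccc6)[C@H](Oc3cc4c(=O)cc(CCc5ccccc5)oc4cc3OCOC)[C@@H](OC(C)(C)O2)[C@@H]2[C@@H]1O[Si](C)(C)C(C)(C)C | intermediate
19 | 1-[6-(ArO)-4,5-(isopropylidenedioxy)-3-(tert-butyldimethylsilyloxy)cyclohex-1-en-1-yl]-5-phenylpentane-1,3-dione (key-step precursor) | C1=C(C(=O)CC(=O)CCc6ccccc6)[C@H](Oc3cc4c(=O)cc(CCc5ccccc5)oc4cc3OCOC)[C@@H](OC(C)(C)O2)[C@@H]2[C@@H]1O[Si](C)(C)C(C)(C)C | intermediate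
20 | C4a-bound Pd(O2CCF3) enolate (divalent palladium) of the cis-fused 4a,8a-dihydro-4H-chromen-4-one, O1 on the upper and palladium on the lower face | O=C1C=C(CCc2ccccc2)O[C@@H]3[C@@]1([Pd]OC(=O)C(F)(F)F)[C@H](Oc5cc6c(=O)cc(CCc7ccccc7)oc6cc5OCOC)[C@@H](OC(C)(C)O4)[C@@H]4[C@@H]3O[Si](C)(C)C(C)(C)C | intermediate (not isolated)
21 | 6,7-O-isopropylidene-8-O-(tert-butyldimethylsilyl)-7'-O-(methoxymethyl) derivative of the target (key-step product) | O=c1cc(CCc2ccccc2)oc2c1[C@H](Oc1cc3c(=O)cc(CCc4ccccc4)oc3cc1OCOC)[C@@H](OC(C)(C)O5)[C@@H]5[C@@H]2O[Si](C)(C)C(C)(C)C | intermediate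
22 | (5S,6S,7R,8S)-6,7,8-trihydroxy-5-{[7-hydroxy-4-oxo-2-(2-phenylethyl)-4H-chromen-6-yl]oxy}-2-(2-phenylethyl)-5,6,7,8-tetrahydro-4H-chromen-4-one | O=c1cc(CCc2ccccc2)oc2c1[C@H](Oc1cc3c(=O)cc(CCc4ccccc4)oc3cc1O)[C@@H](O)[C@@H](O)[C@@H]2O | target

## Step count and least certain steps

Total: 14 steps. Longest linear sequence: 11 steps (1 → 22 through steps 1–6 and 10–14). The aryl branch 10 → 15 takes 3 steps.

**Step 13 (key step).** The most likely failure is loss of the C5 aryloxy group during ring closure. Once the enol oxygen has added to C8a, C4a carries enolate character with the aryloxide in the β-position, and transient zerovalent palladium could also ionise the allylic aryl ether. A second risk is that the β-diketone binds the catalyst as a stable chelate and slows turnover. Fallback, starting from 19: acid-catalysed oxa-Michael closure (CSA cat., CH2Cl2, 0 °C), which generates no enolate, should give the cis-fused 4a,8a-dihydro-4H-chromen-4-one F1. Dehydrogenation of F1 with DDQ in dioxane (hydride abstraction from C8a, which is α to O1) rejoins the route at 21.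

**Step 10.** The phenoxide may attack the C8a terminus, or ionisation on the acetonide face may be slow enough that the (π-allyl)palladium cation loses a β-hydrogen and ring A aromatises. Fallback, starting from 7: O-arylate the secondary hydroxyl directly, keeping its C–O bond. Commercial 5'-bromo-2',4'-dihydroxyacetophenone (CC(=O)c1cc(Br)c(O)cc1O) would be acylated with 11 and cyclised as in step 7 to 6-bromo-7-hydroxy-2-(2-phenylethyl)-4H-chromen-4-one F2. MOMCl and i-Pr2NEt would then give 6-bromo-7-(methoxymethoxy)-2-(2-phenylethyl)-4H-chromen-4-one F3. Palladium-catalysed C–O coupling of F3 with 7 ([Pd(allyl)Cl]2, a bulky di-tert-butylbiarylphosphine of the RockPhos type, Cs2CO3, toluene, 90 °C) would arylate only the secondary hydroxyl and give the tertiary alcohol aryl ether F4. Burgess dehydration of F4, under the same stereochemical control as step 6, returns to 16.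

**Step 6.** Sulfamate formation at the hindered tertiary α-ketol hydroxyl may be slow, allowing acetyl migration or decomposition on heating. Fallback, starting from 6 and bypassing steps 4–6: a Schenck ene reaction with singlet oxygen (O2, hν, tetraphenylporphyrin, CH2Cl2, 0 °C) abstracts hydrogen from the ring methylene geminal to the acetyl group and forms the C–O bond at the β-carbon on the face opposite the acetonide, giving allylic hydroperoxide F5. Reduction of F5 in the same flask with PPh3 gives allylic alcohol F6. Acetylation of F6 (Ac2O, pyridine) returns to 9.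

**Step 11.** Proton transfer from the chromone 2-methylene or from the aldehyde to the enolate, or retro-aldol cleavage on warming, may erode the addition. Fallback, starting from 16: soft enolisation (MgBr2·OEt2, i-Pr2NEt, CH2Cl2, rt) and direct C-acylation of the methyl ketone with 11 reaches 19 in one step without a strong base and makes no new compound. It is not the first choice because the Lewis acid may attack the methoxymethyl acetal.

**Step 14.** Protic acid may ionise the C5–OAr bond (a vinylogous oxocarbenium ion stabilised by O1) before the silyl ether is fully cleaved. Fallback, starting from 21: Me2BBr in CH2Cl2 at −78 °C removes the methoxymethyl and isopropylidene acetals under aprotic conditions to give the 8-O-silyl tetraol F7. Buffered HF·pyridine in THF then removes the silyl group from F7 and gives 22.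

## Further compounds

F1 | step 13 | cis-fused 4a,8a-dihydro adduct of 19 (O1 drawn on the lower face; the ring-fusion configuration is erased in the next operation) | O=C1C=C(CCc2ccccc2)O[C@H]3[C@@H]1[C@H](Oc5cc6c(=O)cc(CCc7ccccc7)oc6cc5OCOC)[C@@H](OC(C)(C)O4)[C@@H]4[C@@H]3O[Si](C)(C)C(C)(C)C
F2 | step 10 | 6-bromo-7-hydroxy-2-(2-phenylethyl)-4H-chromen-4-one | Oc1cc2oc(CCc3ccccc3)cc(=O)c2cc1Br
F3 | step 10 | 6-bromo-7-(methoxymethoxy)-2-(2-phenylethyl)-4H-chromen-4-one | COCOc1cc2oc(CCc3ccccc3)cc(=O)c2cc1Br
F4 | step 10 | 1-[1-hydroxy-2-(ArO)-3,4-(isopropylidenedioxy)-5-(tert-butyldimethylsilyloxy)cyclohexyl]ethanone (2-O-aryl ether of 7) | CC(=O)[C@@]1(O)[C@H](Oc3cc4c(=O)cc(CCc5ccccc5)oc4cc3OCOC)[C@@H](OC(C)(C)O2)[C@@H]2[C@H](O[Si](C)(C)C(C)(C)C)C1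
F5 | step 6 | 1-[6-hydroperoxy-4,5-(isopropylidenedioxy)-3-(tert-butyldimethylsilyloxy)cyclohex-1-en-1-yl]ethanone | C1=C(C(C)=O)[C@H](OO)[C@@H](OC(C)(C)O2)[C@@H]2[C@@H]1O[Si](C)(C)C(C)(C)C
F6 | step 6 | 1-[6-hydroxy-4,5-(isopropylidenedioxy)-3-(tert-butyldimethylsilyloxy)cyclohex-1-en-1-yl]ethanone | C1=C(C(C)=O)[C@H](O)[C@@H](OC(C)(C)O2)[C@@H]2[C@@H]1O[Si](C)(C)C(C)(C)C
F0 | step 11 | none | none
F7 | step 14 | 8-O-(tert-butyldimethylsilyl) derivative of 22 | O=c1cc(CCc2ccccc2)oc2c1[C@H](Oc1cc3c(=O)cc(CCc4ccccc4)oc3cc1O)[C@@H](O)[C@@H](O)[C@@H]2O[Si](C)(C)C(C)(C)C
A1 | alternative 1 | acetonide of methyl (1S,2R)-1,2-dihydroxycyclohexa-3,5-diene-1-carboxylate | COC(=O)[C@]1(OC(C)(C)O2)C=CC=C[C@H]12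
A2 | alternative 1 | 2,3-dioxabicyclo[2.2.2]oct-5-ene endoperoxide of A1, peroxide anti to the acetonide | COC(=O)[C@]1(OC(C)(C)O2)[C@H]3C=C[C@H](OO3)[C@H]12
A3 | alternative 2 | 2-deoxy-4,5-O-isopropylidene-3-O-(4-methoxybenzyl)hexodialdose (open-chain dialdehyde) | O=CC[C@H](OCc1ccc(OC)cc1)[C@@H](OC(C)(C)O3)[C@@H]3C=O
A4 | alternative 2 | 2-hydroxy-3,4-isopropylidenedioxy-5-(4-methoxybenzyloxy)cyclohexanone | O=C2C[C@H](OCc1ccc(OC)cc1)[C@@H](OC(C)(C)O3)[C@@H]3[C@@H]2O
A5 | alternative 3 | 7-benzyloxy-4-oxo-2-(2-phenylethyl)chromen-6-yl 2,3,4-tri-O-benzyl-6-deoxy-α-D-lyxo-hex-5-enopyranoside | C=C1O[C@H](Oc2cc3c(=O)cc(CCc4ccccc4)oc3cc2OCc2ccccc2)[C@@H](OCc2ccccc2)[C@@H](OCc2ccccc2)[C@@H]1OCc1ccccc1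
A6 | alternative 3 | 3-aryloxy-4,5,6-tris(benzyloxy)cyclohexanone (aryl as in A5) | O=C1C[C@H](Oc2cc3c(=O)cc(CCc4ccccc4)oc3cc2OCc2ccccc2)[C@@H](OCc2ccccc2)[C@@H](OCc2ccccc2)[C@@H]1OCc1ccccc1
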